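Numbering: chromene O1–C8a; chain C1'–C12' counted from C2; CO2H on C8'. Cuts: O1–C2 and C4–C4a (pyran ring), C2'–C3', C4'–CH3, C8'–CO2H and C8'–C9'. C3'–C8' come in one piece from hexa-1,5-diyne.
Enabling feature: beside O1 and CH3, C2 carries two two-carbon arms, C3=C4 inside the pyran ring and C1'–C2' at the root of the chain. Written as two ethynyl groups, they make C2 the prochiral centre of a 3-aryloxy-3-methylpenta-1,4-diyne. The C8 methyl group leaves C4a as the only free position ortho to O1.
Forward: O1–C2 is made while C2 is still prochiral. An enantioselective gold(I) 6-endo-dig hydroarylation then spends one alkyne on the pyran ring (the only ring to be closed) and thereby creates C2. The spectator alkyne becomes C1'–C2'.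
Chain: alkyne to vinyl, then hydroboration/B-alkyl Suzuki–Miyaura coupling with an (E)-iodoalkene–ynoate (C2'–C3'). Syn-hydrostannation/iodination and Negishi alkylation at C8' follow, then one fluoride deprotection.
Stereochemistry: C2 comes from catalyst-controlled desymmetrisation and is not at risk later, because O1–C2 is never broken again and no acid, heat or UV light is used. E-C3'=C4' comes from syn-methylalumination and Z-C7'=C8' from syn-hydrostannation, both carried on with retention.

Key step: step 4

Assumption: which antipode of the ligand leads to the (R)-configured ethynylchromene cannot be derived from precedent. It is to be established on the first run. All 2H-chromenes are handled with exclusion of daylight and UV.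

Step 1
Reactants: 1 2-methylbenzene-1,4-diol (2-methylhydroquinone)
Product: 2 2-methyl-4-(triisopropylsilyloxy)phenol
Conditions: TIPSCl (1.0 equiv), imidazole, DMF, 0 °C → rt
Reagents that add atoms: triisopropylsilyl chloride, CC(C)[Si](Cl)(C(C)C)C(C)C
Why: Silylation of a phenol: the bulky silyl chloride should react at the unhindered 4-OH and leave free the OH that is flanked by the methyl group (the later O1).

Step 2
Reactants: 3 ethyl acetate; 4 ethynylmagnesium bromide
Product: 6 3-methylpenta-1,4-diyn-3-ol, via but-3-yn-2-one 5 (not isolated)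
Conditions: 4 (2.3 equiv, 0.5 M in THF), THF, 0 °C → rt; H2O quench
Reagents that add atoms: none
Why: Double Grignard addition to an ester: ynone 5, formed after loss of ethoxide, is more electrophilic than 3 and takes up the second acetylide at once, and no stereocentre arises because the two alkynyl groups are identical.

Step 3
Reactants: 2 2-methyl-4-(triisopropylsilyloxy)phenol; 6 3-methylpenta-1,4-diyn-3-ol
Product: 8 triisopropyl{3-methyl-4-[(3-methylpenta-1,4-diyn-3-yl)oxy]phenoxy}silane, via diynyl trifluoroacetate 7 (not isolated)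
Conditions: 6, (CF3CO)2O, DBU, MeCN, −5 °C; then 2, DBU, CuCl2·2H2O (1 mol %), MeCN, −5 → 0 °C, N2
Reagents that add atoms: none
Why: Copper-catalysed propargylic substitution of a tertiary propargylic ester by a phenol (through a copper allenylidene) is the standard entry to hindered aryl 1,1-disubstituted propargyl ethers, and since C2 is still prochiral the ionising mechanism costs no stereochemical information while the aryl TIPS ether should tolerate DBU at this temperature.

Step 4
Reactants: 8 triisopropyl{3-methyl-4-[(3-methylpenta-1,4-diyn-3-yl)oxy]phenoxy}silane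
Product: 9 (2R)-2-ethynyl-2,8-dimethyl-6-(triisopropylsilyloxy)-2H-chromene
Conditions: DTBM-SEGPHOS(AuCl)2 (3 mol %, the enantiomer that gives the (2R)-chromene), AgNTf2 (6 mol %), 4 Å MS, toluene–CH2Cl2, −20 °C, dark; ee checked by HPLC on a chiral phase
Reagents that add atoms: none
Why: Proposed new method: a cationic gold(I) centre π-activates one of the two enantiotopic ethynyl groups of 8, C4a attacks its terminal carbon (the later C4) anti to gold, and rearomatisation followed by protodeauration leaves the C3=C4 bond, so the O1–C2 bond is never broken and no planar ortho-quinone methide can intervene. The closest known reaction types are the racemic gold(I)- or platinum-catalysed hydroarylation of tertiary aryl propargyl ethers to 2,2-disubstituted 2H-chromenes and the gold(I)-catalysed enantioselective desymmetrisation of 3,3-disubstituted penta-1,4-diynes by tethered N or O nucleophiles; only the use of the arene as nucleophile in such a desymmetrisation is new. The one ring that is closed, the pyran ring, closes in the 6-endo-dig mode (C4–C4a bond), which terminal aryl propargyl ethers prefer over 5-exo-dig. C2 becomes a stereocentre because only one alkyne is consumed, and its configuration is controlled by the C2-symmetric bisphosphine: the dinuclear complex can bind both alkynes at once (one gold each), which fixes the half-chair transition state and puts CH3 and the spectator alkyne into different quadrants of the bulky DTBM-aryl pocket. The step needs ortho-regioselectivity and mono-cyclisation, both secured by the C8 methyl group (only C4a is free, and the product has no ortho position left for the second alkyne), and it needs the racemic thermal propargyl Claisen/oxa-6π path to stay silent, which the low temperature secures. The silyl ether should tolerate the catalyst, and molecular sieves keep alkyne hydration away.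

Step 5
Reactants: 9 (2R)-2-ethynyl-2,8-dimethyl-6-(triisopropylsilyloxy)-2H-chromene
Product: 10 (2S)-2-ethenyl-2,8-dimethyl-6-(triisopropylsilyloxy)-2H-chromene
Conditions: H2 (1 atm), Lindlar catalyst, quinoline, EtOAc–hexane, 0 °C → rt, stopped after 1 equiv H2
Reagents that add atoms: none
Why: Lindlar semihydrogenation: the poisoned catalyst should reduce the terminal alkyne to the vinyl group and leave the 1,2-disubstituted C3=C4 bond, the silyl ether and C2 untouched (the descriptor changes from R to S only because vinyl ranks below C3).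

Step 6
Reactants: 11 hexa-1,5-diyne
Product: 13 (5E)-6-iodo-5-methylhex-5-en-1-yne, via alkenyldimethylalane 12 (not isolated)
Conditions: 11 (3 equiv), Me3Al (1 equiv), Cp2ZrCl2 (0.2 equiv), CH2Cl2, 0 °C → rt; I2, THF, −30 °C
Reagents that add atoms: trimethylaluminium, C[Al](C)C; iodine, II
Why: Zirconium-catalysed methylalumination (Negishi carboalumination) followed by iodinolysis: syn addition of CH3–Al to one terminal alkyne sets the E geometry of C3'=C4', iodine replaces aluminium with retention, and mono-functionalisation of the symmetrical diyne is secured statistically by the excess of volatile 11.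

Step 7
Reactants: 13 (5E)-6-iodo-5-methylhex-5-en-1-yne
Product: 15 2-(trimethylsilyl)ethyl (6E)-7-iodo-6-methylhept-6-en-2-ynoate, via alkynylmagnesium bromide 14 (not isolated)
Conditions: EtMgBr (1.05 equiv), THF, 0 °C → rt; inverse addition to ClCO2CH2CH2SiMe3, THF, −20 °C → rt
Reagents that add atoms: 2-(trimethylsilyl)ethyl chloroformate, C[Si](C)(C)CCOC(=O)Cl
Why: Deprotonation of a terminal alkyne and acylation of the magnesium acetylide with a chloroformate: EtMgBr is basic enough for the alkyne C–H but should not exchange with the unactivated iodoalkene, and inverse addition prevents a second addition to the ynoate.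

Step 8
Reactants: 10 (2S)-2-ethenyl-2,8-dimethyl-6-(triisopropylsilyloxy)-2H-chromene; 15 2-(trimethylsilyl)ethyl (6E)-7-iodo-6-methylhept-6-en-2-ynoate
Product: 17 2-(trimethylsilyl)ethyl (6E)-9-[(2S)-2,8-dimethyl-6-(triisopropylsilyloxy)-2H-chromen-2-yl]-6-methylnon-6-en-2-ynoate, via B-alkyl-9-BBN borane 16 (not isolated)
Conditions: 10, 9-BBN dimer, THF, 0 °C → rt; H2O; then 15, PdCl2(dppf)·CH2Cl2 (5 mol %), AsPh3 (10 mol %), K3PO4 (3 M aq), DMF, rt
Reagents that add atoms: none
Why: Hydroboration/B-alkyl Suzuki–Miyaura coupling: 9-BBN should add only to the monosubstituted vinyl group (boron at C2', remote from O1, so no β-elimination) and not to the hindered styrenic C3=C4 bond, the sp3–sp2 coupling forms C2'–C3' with retention of the E geometry, and the alkenylpalladium species cannot carbopalladate its own ynoate because palladium stands trans to the tether.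

Step 9
Reactants: 17 2-(trimethylsilyl)ethyl (6E)-9-[(2S)-2,8-dimethyl-6-(triisopropylsilyloxy)-2H-chromen-2-yl]-6-methylnon-6-en-2-ynoate
Product: 19 2-(trimethylsilyl)ethyl (2E,6E)-9-[(2S)-2,8-dimethyl-6-(triisopropylsilyloxy)-2H-chromen-2-yl]-2-iodo-6-methylnona-2,6-dienoate, via alpha-stannyl enoate 18 (not isolated)
Conditions: Bu3SnH (slow addition), Pd(PPh3)4 (2 mol %), THF, 0 °C; then I2 in CH2Cl2, −40 °C, titrated to persistent colour
Reagents that add atoms: iodine, II
Why: Palladium-catalysed hydrostannation of a 2-alkynoate followed by iododestannylation: H and Sn add syn with tin at the α-carbon C8', which places C6' cis to the ester, and iodine should replace tin with retention faster than it attacks the alkenes or the silylated arene.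

Step 10
Reactants: 19 2-(trimethylsilyl)ethyl (2E,6E)-9-[(2S)-2,8-dimethyl-6-(triisopropylsilyloxy)-2H-chromen-2-yl]-2-iodo-6-methylnona-2,6-dienoate; 20 5-bromo-2-methylpent-2-ene
Product: 22 2-(trimethylsilyl)ethyl (2Z,6E)-9-[(2S)-2,8-dimethyl-6-(triisopropylsilyloxy)-2H-chromen-2-yl]-6-methyl-2-(4-methylpent-3-en-1-yl)nona-2,6-dienoate, via homoprenylzinc bromide 21 (not isolated)
Conditions: 20, Zn dust (BrCH2CH2Br/TMSCl-activated), LiCl, THF, 50 °C; then 19, PdCl2(dppf) (5 mol %), THF, rt
Reagents that add atoms: none
Why: Negishi coupling of an α-iodo enoate with a primary alkylzinc halide made by direct zinc insertion: C8'–C9' forms with retention and so gives the thermodynamically less favoured Z (angelate-type) enoate, while ester, silyl ether and chromene are inert to the organozinc reagent.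

Step 11
Reactants: 22 2-(trimethylsilyl)ethyl (2Z,6E)-9-[(2S)-2,8-dimethyl-6-(triisopropylsilyloxy)-2H-chromen-2-yl]-6-methyl-2-(4-methylpent-3-en-1-yl)nona-2,6-dienoate
Product: 23 (S)-sargachromenol, (2Z,6E)-9-[(2S)-6-hydroxy-2,8-dimethyl-2H-chromen-2-yl]-6-methyl-2-(4-methylpent-3-en-1-yl)nona-2,6-dienoic acid
Conditions: TBAF (5 equiv), THF, 0 °C → rt, Ar, dark; cold 0.1 M HCl work-up
Reagents that add atoms: none
Why: Fluoride-induced global deprotection: fluoride cleaves the aryl silyl ether and fragments the 2-(trimethylsilyl)ethyl ester (loss of ethene) far from the hindered carbonyl group, so no strong acid, heat or hydroxide, which could isomerise C7'=C8' or open the O1–C2 bond, is needed.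

Compound list
1 | 2-methylbenzene-1,4-diol | Cc1cc(O)ccc1O | starting material
2 | 2-methyl-4-(triisopropylsilyloxy)phenol | Cc1cc(O[Si](C(C)C)(C(C)C)C(C)C)ccc1O | intermediate
3 | ethyl acetate | CCOC(C)=O | starting material
4 | ethynylmagnesium bromide | C#C[Mg]Br | starting material
5 | but-3-yn-2-one | CC(=O)C#C | intermediate
6 | 3-methylpenta-1,4-diyn-3-ol | C#CC(C)(O)C#C | intermediate
7 | 3-methylpenta-1,4-diyn-3-yl trifluoroacetate | C#CC(C)(C#C)OC(=O)C(F)(F)F | intermediate
8 | triisopropyl{3-methyl-4-[(3-methylpenta-1,4-diyn-3-yl)oxy]phenoxy}silane | C#CC(C)(C#C)Oc1ccc(O[Si](C(C)C)(C(C)C)C(C)C)cc1C | intermediate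
9 | (2R)-2-ethynyl-2,8-dimethyl-6-(triisopropylsilyloxy)-2H-chromene | C#C[C@@]1(C)C=Cc2cc(O[Si](C(C)C)(C(C)C)C(C)C)cc(C)c2O1 | intermediate
10 | (2S)-2-ethenyl-2,8-dimethyl-6-(triisopropylsilyloxy)-2H-chromene | C=C[C@@]1(C)C=Cc2cc(O[Si](C(C)C)(C(C)C)C(C)C)cc(C)c2O1 | intermediate
11 | hexa-1,5-diyne | C#CCCC#C | starting material
12 | dimethyl[(1E)-2-methylhex-1-en-5-yn-1-yl]alane | C#CCC/C(C)=C/[Al](C)C | intermediate
13 | (5E)-6-iodo-5-methylhex-5-en-1-yne | C#CCC/C(C)=C/I | intermediate
14 | [(5E)-6-iodo-5-methylhex-5-en-1-yn-1-yl]magnesium bromide | Br[Mg]C#CCC/C(C)=C/I | intermediate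
15 | 2-(trimethylsilyl)ethyl (6E)-7-iodo-6-methylhept-6-en-2-ynoate | C[Si](C)(C)CCOC(=O)C#CCC/C(C)=C/I | intermediate
16 | 9-{2-[(2S)-2,8-dimethyl-6-(triisopropylsilyloxy)-2H-chromen-2-yl]ethyl}-9-borabicyclo[3.3.1]nonane | B1(CC[C@@]3(C)C=Cc4cc(O[Si](C(C)C)(C(C)C)C(C)C)cc(C)c4O3)C2CCCC1CCC2 | intermediate
17 | 2-(trimethylsilyl)ethyl (6E)-9-[(2S)-2,8-dimethyl-6-(triisopropylsilyloxy)-2H-chromen-2-yl]-6-methylnon-6-en-2-ynoate | C[Si](C)(C)CCOC(=O)C#CCC/C(C)=C/CC[C@@]1(C)C=Cc2cc(O[Si](C(C)C)(C(C)C)C(C)C)cc(C)c2O1 | intermediate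
18 | 2-(trimethylsilyl)ethyl (2E,6E)-9-[(2S)-2,8-dimethyl-6-(triisopropylsilyloxy)-2H-chromen-2-yl]-6-methyl-2-(tributylstannyl)nona-2,6-dienoate | CCCC[Sn](CCCC)(CCCC)/C(=C/CC/C(C)=C/CC[C@@]1(C)C=Cc2cc(O[Si](C(C)C)(C(C)C)C(C)C)cc(C)c2O1)C(=O)OCC[Si](C)(C)C | intermediate
19 | 2-(trimethylsilyl)ethyl (2E,6E)-9-[(2S)-2,8-dimethyl-6-(triisopropylsilyloxy)-2H-chromen-2-yl]-2-iodo-6-methylnona-2,6-dienoate | I/C(=C/CC/C(C)=C/CC[C@@]1(C)C=Cc2cc(O[Si](C(C)C)(C(C)C)C(C)C)cc(C)c2O1)C(=O)OCC[Si](C)(C)C | intermediate
20 | 5-bromo-2-methylpent-2-ene | CC(C)=CCCBr | starting material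
21 | (4-methylpent-3-en-1-yl)zinc bromide | CC(C)=CCC[Zn]Br | intermediate
22 | 2-(trimethylsilyl)ethyl (2Z,6E)-9-[(2S)-2,8-dimethyl-6-(triisopropylsilyloxy)-2H-chromen-2-yl]-6-methyl-2-(4-methylpent-3-en-1-yl)nona-2,6-dienoate | CC(C)=CCC/C(=C/CC/C(C)=C/CC[C@@]1(C)C=Cc2cc(O[Si](C(C)C)(C(C)C)C(C)C)cc(C)c2O1)C(=O)OCC[Si](C)(C)C | intermediate
23 | (S)-sargachromenol | CC(C)=CCC/C(=C/CC/C(C)=C/CC[C@@]1(C)C=Cc2cc(O)cc(C)c2O1)C(=O)O | target

Total step count: 11. Longest linear sequence: 8 steps (1 or 2, then 3, 4, 5, 8, 9, 10, 11).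

Steps most likely to fail

1. Step 4 (Proposed new method).
- What may go wrong: poor discrimination of the two enantiotopic alkynes, because CH3 and C≡CH differ little in size. The catalyst may be deactivated by σ,π-digold acetylide formation. The doubly propargylic C2–O bond may ionise.
- Fallback (sets out from 8, comes back at 9): 8 is cyclised with an achiral cationic gold(I) catalyst (Ph3PAuNTf2, CH2Cl2, rt), the known racemic hydroarylation of tertiary aryl propargyl ethers. This gives racemic 2-ethynyl-2,8-dimethyl-6-(triisopropylsilyloxy)-2H-chromene F1. F1 is resolved by preparative SFC on a chiral stationary phase into 9 and its antipode (2S)-2-ethynyl-2,8-dimethyl-6-(triisopropylsilyloxy)-2H-chromene F2. F2 is returned to F1 by UV irradiation (reversible photochemical oxa-6π opening of the O1–C2 bond of 2H-chromenes) and resolved again.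

2. Step 3.
- What may go wrong: elimination of the doubly propargylic ester to a cross-conjugated enediyne, attack of the phenoxide at an alkyne terminus, or oxidative dimerisation of the terminal alkynes.
- Fallback (sets out from 6, comes back at 8): the ether is closed at the other C–O bond (C8a–O1) by SNAr. 6 is deprotonated with KHMDS (1 equiv, THF–DMF, 0 °C) and arylated with commercial 4-fluoro-3-methylbenzaldehyde to 3-methyl-4-[(3-methylpenta-1,4-diyn-3-yl)oxy]benzaldehyde F3. Baeyer–Villiger (Dakin-type) oxidation with mCPBA in CH2Cl2 gives 3-methyl-4-[(3-methylpenta-1,4-diyn-3-yl)oxy]phenyl formate F4. Methanolysis (cat. K2CO3, MeOH) gives 3-methyl-4-[(3-methylpenta-1,4-diyn-3-yl)oxy]phenol F5, and silylation (TIPSCl, imidazole, DMF) gives 8.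

3. Step 8.
- What may go wrong: conjugate attack of base, arsine or phosphine, or residual borane on the electrophilic ynoate; hydrolysis of the ester; slow transmetalation of the hindered borane.
- Fallback (sets out from 10 and 13, comes back at 17): the alkyne is carried through the coupling in C-silylated form and the carboxyl carbon is added afterwards. Acetylide 14 (from 13 as in step 7) is quenched with TMSCl to [(5E)-6-iodo-5-methylhex-5-en-1-yn-1-yl]trimethylsilane F6. Borane 16 (from 10) is coupled with F6 under the conditions of step 8 to (2S)-2,8-dimethyl-2-[(3E)-4-methyl-8-(trimethylsilyl)oct-3-en-7-yn-1-yl]-6-(triisopropylsilyloxy)-2H-chromene F7. K2CO3/MeOH removes the C-silyl group to give (2S)-2,8-dimethyl-2-[(3E)-4-methyloct-3-en-7-yn-1-yl]-6-(triisopropylsilyloxy)-2H-chromene F8. EtMgBr converts F8 into the bromomagnesium acetylide of F8 F9, which is acylated with 2-(trimethylsilyl)ethyl chloroformate to 17.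

Further compounds
F1 | step 4 | racemic 2-ethynyl-2,8-dimethyl-6-(triisopropylsilyloxy)-2H-chromene | C#CC1(C)C=Cc2cc(O[Si](C(C)C)(C(C)C)C(C)C)cc(C)c2O1
F2 | step 4 | (2S)-2-ethynyl-2,8-dimethyl-6-(triisopropylsilyloxy)-2H-chromene | C#C[C@]1(C)C=Cc2cc(O[Si](C(C)C)(C(C)C)C(C)C)cc(C)c2O1
F3 | step 3 | 3-methyl-4-[(3-methylpenta-1,4-diyn-3-yl)oxy]benzaldehyde | C#CC(C)(C#C)Oc1ccc(C=O)cc1C
F4 | step 3 | 3-methyl-4-[(3-methylpenta-1,4-diyn-3-yl)oxy]phenyl formate | C#CC(C)(C#C)Oc1ccc(OC=O)cc1C
F5 | step 3 | 3-methyl-4-[(3-methylpenta-1,4-diyn-3-yl)oxy]phenol | C#CC(C)(C#C)Oc1ccc(O)cc1C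
F6 | step 8 | [(5E)-6-iodo-5-methylhex-5-en-1-yn-1-yl]trimethylsilane | C[Si](C)(C)C#CCC/C(C)=C/I
F7 | step 8 | (2S)-2,8-dimethyl-2-[(3E)-4-methyl-8-(trimethylsilyl)oct-3-en-7-yn-1-yl]-6-(triisopropylsilyloxy)-2H-chromene | C[Si](C)(C)C#CCC/C(C)=C/CC[C@@]1(C)C=Cc2cc(O[Si](C(C)C)(C(C)C)C(C)C)cc(C)c2O1
F8 | step 8 | (2S)-2,8-dimethyl-2-[(3E)-4-methyloct-3-en-7-yn-1-yl]-6-(triisopropylsilyloxy)-2H-chromene | C#CCC/C(C)=C/CC[C@@]1(C)C=Cc2cc(O[Si](C(C)C)(C(C)C)C(C)C)cc(C)c2O1
F9 | step 8 | bromomagnesium acetylide of F8 | Br[Mg]C#CCC/C(C)=C/CC[C@@]1(C)C=Cc2cc(O[Si](C(C)C)(C(C)C)C(C)C)cc(C)c2O1
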